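The bicyclo[3.2.1]octan-8-one is cut at the C-6–C-7 bond, the link between the methyl-bearing and the aryl-bearing carbon of the two-carbon bridge, which opens the cyclopentanone ring C-1/C-8/C-5/C-6/C-7 to a 2,2,6,6-tetrasubstituted cyclohex-3-enone. Its methoxy-bearing α-carbon carries a benzylic thionocarbonate, the other α-carbon a vinyl and a propargyl (masked allyl) group. Tin-mediated C–O fragmentation gives one planar benzylic radical from either carbinol epimer; its 5-exo addition to the cis vinyl group closes the bridge, turns the vinyl CH2 into the methyl group and sets both bridge stereocentres. The rigid bicycle then directs exo cis-dihydroxylation.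

Key step: step 8

Remark: the carbinol centre made in step 2 is drawn as the expected threo isomer; it is erased in step 8, so the erythro isomer would serve equally.

Step 1
Reactants: 1 cyclohexane-1,2-dione
Product: 2 2-methoxycyclohex-2-en-1-one
Conditions: MeOH, p-TsOH (cat.), benzene, reflux, Dean–Stark
Reagents that add atoms: methanol, CO
Why: Acid-catalysed enol ether formation on the enolised 1,2-dione, with loss of water, should give the conjugated 2-methoxy enone and creates no stereocentre.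

Step 2
Reactants: 2 2-methoxycyclohex-2-en-1-one; 3 3,4,5-trimethoxybenzaldehyde
Product: 6 rac-(2R)-2-[(S)-{[tert-butyl(dimethyl)silyl]oxy}(3,4,5-trimethoxyphenyl)methyl]-2-methoxycyclohex-3-en-1-one, via potassium dienolate 4 (not isolated), via potassium aldolate 5 (not isolated)
Conditions: KN(SiMe3)2 (0.95 equiv), THF, −78 to −20 °C; 3, −78 °C; t-BuMe2SiOTf, −78 to 0 °C
Reagents that add atoms: tert-butyldimethylsilyl trifluoromethanesulfonate, CC(C)(C)[Si](C)(C)OS(=O)(=O)C(F)(F)F
Why: With a slight deficit of base the enolates should equilibrate by proton transfer to the linear, fully conjugated dienolate 4, which adds to the aldehyde through its α-carbon in a closed chair transition state (deconjugative aldol addition), so the quaternary methoxy carbon and the carbinol carbon form as the racemic threo pair, and the aldolate 5 is silylated in the flask before it can revert.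

Step 3
Reactants: 6 rac-(2R)-2-[(S)-{[tert-butyl(dimethyl)silyl]oxy}(3,4,5-trimethoxyphenyl)methyl]-2-methoxycyclohex-3-en-1-one
Product: 7 (2R)-2-[(S)-{[tert-butyl(dimethyl)silyl]oxy}(3,4,5-trimethoxyphenyl)methyl]-2-methoxycyclohex-3-en-1-one
Conditions: preparative SFC, amylose tris(3,5-dimethylphenylcarbamate) phase, CO2/i-PrOH
Reagents that add atoms: none
Why: Chromatography on a chiral stationary phase (resolution of a racemate) separates the enantiomers and so fixes the absolute configuration of the quaternary carbon that becomes C-1 of the target.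

Step 4
Reactants: 7 (2R)-2-[(S)-{[tert-butyl(dimethyl)silyl]oxy}(3,4,5-trimethoxyphenyl)methyl]-2-methoxycyclohex-3-en-1-one
Product: 10 (2R,6E)-2-[(S)-{[tert-butyl(dimethyl)silyl]oxy}(3,4,5-trimethoxyphenyl)methyl]-6-ethylidene-2-methoxycyclohex-3-en-1-one, via lithium aldolate 8 (not isolated), via mesylate 9 (not isolated)
Conditions: LiN(i-Pr)2, THF, −78 °C; MeCHO; MeSO2Cl, −78 to 0 °C; DBU, 0 °C to rt
Reagents that add atoms: acetaldehyde, CC=O
Why: The ketone can enolise only toward C-6 because C-2 is quaternary, so aldol addition to acetaldehyde, mesylation of the aldolate and E1cB elimination (aldol condensation) should give the more stable (E)-ethylidene ketone with the stereocentres of 7 untouched.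

Step 5
Reactants: 10 (2R,6E)-2-[(S)-{[tert-butyl(dimethyl)silyl]oxy}(3,4,5-trimethoxyphenyl)methyl]-6-ethylidene-2-methoxycyclohex-3-en-1-one
Product: 12 (2R,6S)-2-[(S)-{[tert-butyl(dimethyl)silyl]oxy}(3,4,5-trimethoxyphenyl)methyl]-6-ethenyl-2-methoxy-6-(prop-2-yn-1-yl)cyclohex-3-en-1-one, via lithium dienolate 11 (not isolated)
Conditions: LiN(i-Pr)2, HMPA, THF, −78 °C; HC≡CCH2Br, −78 to −40 °C
Reagents that add atoms: 3-bromoprop-1-yne, C#CCBr
Why: Lacking α′-hydrogens, the enone is deprotonated at the ethylidene methyl group to the dienolate 11, which is alkylated at its α-carbon (deconjugative alkylation); its ring is an almost flat 1,4-cyclohexadiene, so the bromide should attack the face of the small methoxy group, anti to the bulky silyloxybenzyl arm on C-2, which sets the new quaternary centre with the vinyl group cis to that arm.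

Step 6
Reactants: 12 (2R,6S)-2-[(S)-{[tert-butyl(dimethyl)silyl]oxy}(3,4,5-trimethoxyphenyl)methyl]-6-ethenyl-2-methoxy-6-(prop-2-yn-1-yl)cyclohex-3-en-1-one
Product: 13 (2R,6S)-6-ethenyl-2-[(S)-hydroxy(3,4,5-trimethoxyphenyl)methyl]-2-methoxy-6-(prop-2-yn-1-yl)cyclohex-3-en-1-one
Conditions: HF·pyridine, THF, 0 °C to rt
Reagents that add atoms: none
Why: Fluoride cleaves the silyl ether under non-basic, non-ionising conditions (desilylation), so neither retro-aldol cleavage nor a 1,2-shift toward the benzylic carbon should intervene.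

Step 7
Reactants: 13 (2R,6S)-6-ethenyl-2-[(S)-hydroxy(3,4,5-trimethoxyphenyl)methyl]-2-methoxy-6-(prop-2-yn-1-yl)cyclohex-3-en-1-one
Product: 14 O-{(S)-[(1R,5S)-5-ethenyl-1-methoxy-6-oxo-5-(prop-2-yn-1-yl)cyclohex-2-en-1-yl](3,4,5-trimethoxyphenyl)methyl} O-phenyl carbonothioate
Conditions: PhOC(S)Cl, DMAP, pyridine, CH2Cl2, 0 °C to rt
Reagents that add atoms: O-phenyl chlorothionoformate, S=C(Cl)Oc1ccccc1
Why: DMAP-catalysed O-acylation of the hindered secondary alcohol should give the O-aryl thionocarbonate needed for radical C–O cleavage (Barton–McCombie precursor) without touching the stereocentres.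

Step 8
Reactants: 14 O-{(S)-[(1R,5S)-5-ethenyl-1-methoxy-6-oxo-5-(prop-2-yn-1-yl)cyclohex-2-en-1-yl](3,4,5-trimethoxyphenyl)methyl} O-phenyl carbonothioate
Product: 17 (1R,5S,6R,7S)-1-methoxy-6-methyl-5-(prop-2-yn-1-yl)-7-(3,4,5-trimethoxyphenyl)bicyclo[3.2.1]oct-2-en-8-one, via benzylic radical 15 (not isolated), via primary radical 16 (not isolated)
Conditions: Bu3SnH (1.2 equiv, syringe pump), AIBN (0.2 equiv), benzene (0.02 M), 80 °C
Reagents that add atoms: none
Why: The stannyl radical adds to the thiocarbonyl sulfur and the adduct fragments at the benzylic C–O bond to the planar benzylic radical 15, so both carbinol epimers of 14 converge; 15 adds to the internal carbon of the cis vinyl group and the primary radical 16 takes hydrogen from Bu3SnH, which turns the vinyl CH2 into the C-6 methyl group. The closest known reaction type is a Barton–McCombie C–O homolysis used to start a tin hydride 5-exo-trig radical cyclisation. The ring closed is the cyclopentanone ring C-1/C-8/C-5/C-6/C-7 by 5-exo-trig attack, which completes the bicyclo[3.2.1]octene; the propargyl arm is trans across the ring and the ring alkene would need a 3-exo closure, so neither can be reached. C-7 should be set by the radical conformation with the aryl group exo, away from the cyclohexene ring; C-6 follows from the vinyl rotamer that keeps its CH2 terminus endo and trans to the aryl group, and because closure of a benzylic radical is reversible the more stable trans isomer should be the one drained by hydrogen transfer. The step needs 5-exo closure to beat direct reduction, the 6-endo mode, 1,2-acyl or vinyl shifts and stannyl addition to the alkyne; this rests on slow hydrogen transfer from Bu3SnH to benzylic radicals compared with primary ones, on the benzylic stabilisation of 15 that disfavours the strained 3-exo intermediates of such shifts, and on stannyl attack being much faster at C=S than at C≡C.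

Step 9
Reactants: 17 (1R,5S,6R,7S)-1-methoxy-6-methyl-5-(prop-2-yn-1-yl)-7-(3,4,5-trimethoxyphenyl)bicyclo[3.2.1]oct-2-en-8-one
Product: 18 (1S,2S,3S,5R,6R,7S)-2,3-dihydroxy-1-methoxy-6-methyl-5-(prop-2-yn-1-yl)-7-(3,4,5-trimethoxyphenyl)bicyclo[3.2.1]octan-8-one
Conditions: OsO4 (5 mol %), NMO, acetone/H2O, 0 °C to rt
Reagents that add atoms: osmium tetroxide, O=[Os](=O)(=O)=O; N-methylmorpholine N-oxide, C[N+]1([O-])CCOCC1; water, O
Why: Catalytic osmylation (Upjohn dihydroxylation) should add both oxygens to the ring alkene from the face opposite the two-carbon bridge, whose endo methyl group blocks the other face, giving the cis-diol with the C-2 and C-3 configurations of the target while the alkyne reacts far more slowly.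

Step 10
Reactants: 18 (1S,2S,3S,5R,6R,7S)-2,3-dihydroxy-1-methoxy-6-methyl-5-(prop-2-yn-1-yl)-7-(3,4,5-trimethoxyphenyl)bicyclo[3.2.1]octan-8-one
Product: 20 (1S,2S,3S,5R,6R,7S)-2-hydroxy-1,3-dimethoxy-6-methyl-5-(prop-2-yn-1-yl)-7-(3,4,5-trimethoxyphenyl)bicyclo[3.2.1]octan-8-one, via stannylene acetal 19 (not isolated)
Conditions: Bu2SnO, toluene, reflux (−H2O); MeI, CsF, DMF, rt
Reagents that add atoms: iodomethane, CI
Why: The dibutylstannylene acetal of the cis-diol should be alkylated at its equatorial, less hindered oxygen on C-3 (stannylene-mediated regioselective O-methylation), leaving the axial hydroxyl on C-2 free and never forming a free alkoxide that could undergo retro-aldol cleavage.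

Step 11
Reactants: 20 (1S,2S,3S,5R,6R,7S)-2-hydroxy-1,3-dimethoxy-6-methyl-5-(prop-2-yn-1-yl)-7-(3,4,5-trimethoxyphenyl)bicyclo[3.2.1]octan-8-one
Product: 21 (1S,2S,3S,5R,6R,7S)-2-hydroxy-1,3-dimethoxy-6-methyl-5-(prop-2-en-1-yl)-7-(3,4,5-trimethoxyphenyl)bicyclo[3.2.1]octan-8-one
Conditions: H2 (1 atm), Pd/CaCO3 poisoned with Pb(OAc)2, quinoline, EtOAc, rt
Reagents that add atoms: none
Why: Semihydrogenation over the poisoned palladium catalyst (Lindlar reduction) should stop at the terminal alkene, unmasking the allyl group without touching the ketone or the stereocentres.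

Compound list

1 | cyclohexane-1,2-dione | O=C1CCCCC1=O | starting material
2 | 2-methoxycyclohex-2-en-1-one | COC1=CCCCC1=O | intermediate
3 | 3,4,5-trimethoxybenzaldehyde | COc1cc(C=O)cc(OC)c1OC | starting material
4 | potassium 2-methoxycyclohexa-1,3-dien-1-olate (linear dienolate) | [K+].[O-]C1=C(OC)C=CCC1 | intermediate
5 | potassium rac-(S)-[(1R)-1-methoxy-6-oxocyclohex-2-en-1-yl](3,4,5-trimethoxyphenyl)methanolate (both enantiomers written) | C1CC=C[C@](OC)(C1=O)[C@@H]([O-])c1cc(OC)c(OC)c(OC)c1.[K+].C1CC=C[C@@](OC)(C1=O)[C@H]([O-])c1cc(OC)c(OC)c(OC)c1.[K+] | intermediate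
6 | rac-(2R)-2-[(S)-{[tert-butyl(dimethyl)silyl]oxy}(3,4,5-trimethoxyphenyl)methyl]-2-methoxycyclohex-3-en-1-one (both enantiomers written) | C1CC=C[C@](OC)(C1=O)[C@@H](O[Si](C)(C)C(C)(C)C)c1cc(OC)c(OC)c(OC)c1.C1CC=C[C@@](OC)(C1=O)[C@H](O[Si](C)(C)C(C)(C)C)c1cc(OC)c(OC)c(OC)c1 | intermediate
7 | (2R)-2-[(S)-{[tert-butyl(dimethyl)silyl]oxy}(3,4,5-trimethoxyphenyl)methyl]-2-methoxycyclohex-3-en-1-one | C1CC=C[C@](OC)(C1=O)[C@@H](O[Si](C)(C)C(C)(C)C)c1cc(OC)c(OC)c(OC)c1 | intermediate
8 | lithium 1-{(5R)-5-[(S)-{[tert-butyl(dimethyl)silyl]oxy}(3,4,5-trimethoxyphenyl)methyl]-5-methoxy-6-oxocyclohex-3-en-1-yl}ethan-1-olate (epimers at ring C-1 and at the carbinol carbon) | CC([O-])C1CC=C[C@](OC)(C1=O)[C@@H](O[Si](C)(C)C(C)(C)C)c1cc(OC)c(OC)c(OC)c1.[Li+] | intermediate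
9 | 1-{(5R)-5-[(S)-{[tert-butyl(dimethyl)silyl]oxy}(3,4,5-trimethoxyphenyl)methyl]-5-methoxy-6-oxocyclohex-3-en-1-yl}ethyl methanesulfonate (epimer mixture) | CC(OS(C)(=O)=O)C1CC=C[C@](OC)(C1=O)[C@@H](O[Si](C)(C)C(C)(C)C)c1cc(OC)c(OC)c(OC)c1 | intermediate
10 | (2R,6E)-2-[(S)-{[tert-butyl(dimethyl)silyl]oxy}(3,4,5-trimethoxyphenyl)methyl]-6-ethylidene-2-methoxycyclohex-3-en-1-one | C/C=C1/C(=O)[C@@](OC)(C=CC1)[C@@H](O[Si](C)(C)C(C)(C)C)c1cc(OC)c(OC)c(OC)c1 | intermediate
11 | lithium (6R)-6-[(S)-{[tert-butyl(dimethyl)silyl]oxy}(3,4,5-trimethoxyphenyl)methyl]-2-ethenyl-6-methoxycyclohexa-1,4-dien-1-olate | [Li+].[O-]C1=C(C=C)CC=C[C@@]1(OC)[C@@H](O[Si](C)(C)C(C)(C)C)c1cc(OC)c(OC)c(OC)c1 | intermediate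
12 | (2R,6S)-2-[(S)-{[tert-butyl(dimethyl)silyl]oxy}(3,4,5-trimethoxyphenyl)methyl]-6-ethenyl-2-methoxy-6-(prop-2-yn-1-yl)cyclohex-3-en-1-one | C#CC[C@]1(C=C)CC=C[C@](OC)(C1=O)[C@@H](O[Si](C)(C)C(C)(C)C)c1cc(OC)c(OC)c(OC)c1 | intermediate
13 | (2R,6S)-6-ethenyl-2-[(S)-hydroxy(3,4,5-trimethoxyphenyl)methyl]-2-methoxy-6-(prop-2-yn-1-yl)cyclohex-3-en-1-one | C#CC[C@]1(C=C)CC=C[C@](OC)(C1=O)[C@@H](O)c1cc(OC)c(OC)c(OC)c1 | intermediate
14 | O-{(S)-[(1R,5S)-5-ethenyl-1-methoxy-6-oxo-5-(prop-2-yn-1-yl)cyclohex-2-en-1-yl](3,4,5-trimethoxyphenyl)methyl} O-phenyl carbonothioate | C#CC[C@]1(C=C)CC=C[C@](OC)(C1=O)[C@@H](OC(=S)Oc1ccccc1)c1cc(OC)c(OC)c(OC)c1 | intermediate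
15 | benzylic radical from 14 after loss of the thiocarbonate group (ring stereocentres unchanged) | C#CC[C@]1(C=C)CC=C[C@](OC)(C1=O)[CH]c1cc(OC)c(OC)c(OC)c1 | intermediate
16 | primary alkyl radical with the skeleton of 17, CH2 radical in place of the 6-methyl group | C#CC[C@]12CC=C[C@](OC)(C1=O)[C@H](c1cc(OC)c(OC)c(OC)c1)[C@H]2[CH2] | intermediate
17 | (1R,5S,6R,7S)-1-methoxy-6-methyl-5-(prop-2-yn-1-yl)-7-(3,4,5-trimethoxyphenyl)bicyclo[3.2.1]oct-2-en-8-one | C#CC[C@]12CC=C[C@](OC)(C1=O)[C@H](c1cc(OC)c(OC)c(OC)c1)[C@H]2C | intermediate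
18 | (1S,2S,3S,5R,6R,7S)-2,3-dihydroxy-1-methoxy-6-methyl-5-(prop-2-yn-1-yl)-7-(3,4,5-trimethoxyphenyl)bicyclo[3.2.1]octan-8-one | C#CC[C@]12C[C@H](O)[C@H](O)[C@](OC)(C1=O)[C@H](c1cc(OC)c(OC)c(OC)c1)[C@H]2C | intermediate
19 | 2,3-O-dibutylstannylene acetal of 18 (2,2-dibutyl-1,3,2-dioxastannolane fused at C-2/C-3) | C#CC[C@]12C[C@@H]3O[Sn](CCCC)(CCCC)O[C@@H]3[C@](OC)(C1=O)[C@H](c1cc(OC)c(OC)c(OC)c1)[C@H]2C | intermediate
20 | (1S,2S,3S,5R,6R,7S)-2-hydroxy-1,3-dimethoxy-6-methyl-5-(prop-2-yn-1-yl)-7-(3,4,5-trimethoxyphenyl)bicyclo[3.2.1]octan-8-one | C#CC[C@]12C[C@H](OC)[C@H](O)[C@](OC)(C1=O)[C@H](c1cc(OC)c(OC)c(OC)c1)[C@H]2C | intermediate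
21 | (1S,2S,3S,5R,6R,7S)-2-hydroxy-1,3-dimethoxy-6-methyl-5-(prop-2-en-1-yl)-7-(3,4,5-trimethoxyphenyl)bicyclo[3.2.1]octan-8-one (CNP0275320.2) | C=CC[C@]12C[C@H](OC)[C@H](O)[C@](OC)(C1=O)[C@H](c1cc(OC)c(OC)c(OC)c1)[C@H]2C | target

Total step count: 11. Longest linear sequence: 11 steps (1 to 21).

Steps most likely to fail

Step 8 (key step). The benzylic radical may be reduced before it cyclises, the reversible closure may drift to the 6-endo mode or to the cis C-6/C-7 relationship, and stannyl radicals may add to the alkyne.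

Step 2. Deprotonation may occur at the α′-methylene instead of the γ-position, the dienolate may react through its γ-carbon, or the aldolate may revert before silylation. The fallback sets out from 2. Wohl–Ziegler bromination (NBS, AIBN) should give 4-bromo-2-methoxycyclohex-2-en-1-one F1. Indium powder and 3 in THF/H2O (Barbier reaction) form the allylindium species at a defined position, and it should add to the aldehyde through ring C-2 to give rac-(2R)-2-[(S)-hydroxy(3,4,5-trimethoxyphenyl)methyl]-2-methoxycyclohex-3-en-1-one F2. Silylation with t-BuMe2SiOTf and 2,6-lutidine returns to 6.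

Step 5. The propargyl bromide may enter on the face of the silyloxybenzyl arm (wrong facial sense). The fallback inverts the order of bond formation at C-6 and sets out from 7. Propargylation (LiN(i-Pr)2; 3-bromoprop-1-yne) should give (2R)-2-[(S)-{[tert-butyl(dimethyl)silyl]oxy}(3,4,5-trimethoxyphenyl)methyl]-2-methoxy-6-(prop-2-yn-1-yl)cyclohex-3-en-1-one F3. Its lithium enolate is then added to acetaldehyde to give (2R,6S)-2-[(S)-{[tert-butyl(dimethyl)silyl]oxy}(3,4,5-trimethoxyphenyl)methyl]-6-(1-hydroxyethyl)-2-methoxy-6-(prop-2-yn-1-yl)cyclohex-3-en-1-one F4. Syn-dehydration with Burgess reagent, possible only toward the methyl group, returns to 12. In this order the two-carbon unit enters last, so the same facial preference now places it on the required face.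

Further compounds

F1 | step 2 | 4-bromo-2-methoxycyclohex-2-en-1-one (racemic) | COC1=CC(Br)CCC1=O
F2 | step 2 | rac-(2R)-2-[(S)-hydroxy(3,4,5-trimethoxyphenyl)methyl]-2-methoxycyclohex-3-en-1-one (both enantiomers written) | C1CC=C[C@](OC)(C1=O)[C@@H](O)c1cc(OC)c(OC)c(OC)c1.C1CC=C[C@@](OC)(C1=O)[C@H](O)c1cc(OC)c(OC)c(OC)c1
F3 | step 5 | (2R)-2-[(S)-{[tert-butyl(dimethyl)silyl]oxy}(3,4,5-trimethoxyphenyl)methyl]-2-methoxy-6-(prop-2-yn-1-yl)cyclohex-3-en-1-one (C-6 epimers) | C#CCC1CC=C[C@](OC)(C1=O)[C@@H](O[Si](C)(C)C(C)(C)C)c1cc(OC)c(OC)c(OC)c1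
F4 | step 5 | (2R,6S)-2-[(S)-{[tert-butyl(dimethyl)silyl]oxy}(3,4,5-trimethoxyphenyl)methyl]-6-(1-hydroxyethyl)-2-methoxy-6-(prop-2-yn-1-yl)cyclohex-3-en-1-one (carbinol epimers) | C#CC[C@]1(C(C)O)CC=C[C@](OC)(C1=O)[C@@H](O[Si](C)(C)C(C)(C)C)c1cc(OC)c(OC)c(OC)c1
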